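**Retrosynthetic overview**
- Final step is global hydrogenolysis of four benzyl groups; the pyranone ring is closed last by an intramolecular Wittig reaction of an O-acylated (2-hydroxyaroyl)methylene phosphorane.
- The key disconnection is the aryl ester C–O bond, giving phosphorane 12 (heptyl-chromone half) and homophthalic half-ester 17 (benzoic acid half).
- 17 comes from benzyl orsellinate by O-benzylation and lateral lithiation/CO2. 12 comes from 2,4-dihydroxy-6-heptylacetophenone by 4-O-benzylation, α-bromination and PPh3.
- Both resorcinol rings are built de novo by Diels–Alder/aromatisation of one common diene (3) with alkynone 8 and alkynoate 14.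
- Ring order: the two benzene rings in parallel, then the pyranone.

Assumption: siphulin has no stereocentres or stereogenic double bonds, so it is achiral and the SMILES defines the target completely; no stereocontrol is needed.

**Common diene**

Step 1
Reactants: 1 methyl acetoacetate
Product: 2 methyl 3-(trimethylsilyloxy)but-2-enoate (E/Z mixture, geometry irrelevant)
Conditions: TMSCl, Et3N, hexane, rt
Reagents that add atoms: chlorotrimethylsilane, C[Si](C)(C)Cl
Why: O-silylation of the enolised β-keto ester (silyl enol ether formation).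

Step 2
Reactants: 2
Product: 3 1-methoxy-1,3-bis(trimethylsilyloxy)buta-1,3-diene (Chan's diene)
Conditions: LDA, THF, −78 °C; TMSCl, −78 → 0 °C; distil
Reagents that add atoms: chlorotrimethylsilane, C[Si](C)(C)Cl
Why: γ-deprotonation to the dienolate and O-silylation gives the silyl ketene acetal diene.

**Left half (heptyl-chromone precursor)**

Step 3
Reactants: 4 1-bromoheptane; 5 lithium acetylide–ethylenediamine complex
Product: 6 non-1-yne
Conditions: DMSO, 10–25 °C
Reagents that add atoms: none
Why: SN2 alkylation of acetylide by a primary bromide.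

Step 4
Reactants: 6 non-1-yne; 7 N-methoxy-N-methylacetamide
Product: 8 undec-3-yn-2-one
Conditions: n-BuLi, THF, −78 °C; then 7, −78 → 0 °C; aq. NH4Cl
Reagents that add atoms: none
Why: Weinreb amide acylation of the lithium acetylide stops at the ketone through the chelated tetrahedral intermediate.

Step 5
Reactants: 8 undec-3-yn-2-one; 3 Chan's diene
Product: 9 1-(2-heptyl-4,6-dihydroxyphenyl)ethan-1-one
Conditions: 3 (1.5–2 equiv), toluene, 80–100 °C, sealed, no Lewis acid; then 1 M HCl/THF, rt
Reagents that add atoms: none
Why: Diels–Alder/aromatisation; the nucleophilic CH2 terminus of the diene bonds to the alkynone β-carbon, so the acetyl group ends up between the ester-derived OH and the heptyl group, and loss of MeOH plus desilylation gives the resorcinol.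

Step 6
Reactants: 9
Product: 10 1-[4-(benzyloxy)-2-heptyl-6-hydroxyphenyl]ethan-1-one
Conditions: BnBr (1.05 equiv), K2CO3, acetone, reflux
Reagents that add atoms: benzyl bromide, BrCc1ccccc1
Why: Williamson etherification selective for the para OH, because the ortho OH is hydrogen-bonded to the ketone and much less nucleophilic.

Step 7
Reactants: 10
Product: 11 1-[4-(benzyloxy)-2-heptyl-6-hydroxyphenyl]-2-bromoethan-1-one
Conditions: CuBr2 (2 equiv), EtOAc/CHCl3 1:1, reflux
Reagents that add atoms: copper(II) bromide, Br[Cu]Br
Why: CuBr2 α-bromination through the copper enolate favours the ketone side chain over the electron-rich ring, as with related 2-hydroxy-4,6-dialkoxyacetophenones.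

Step 8
Reactants: 11
Product: 12 1-[4-(benzyloxy)-2-heptyl-6-hydroxyphenyl]-2-(triphenyl-λ5-phosphanylidene)ethan-1-one
Conditions: PPh3, toluene, rt → 50 °C (phosphonium bromide); then aq. Na2CO3/CH2Cl2
Reagents that add atoms: triphenylphosphine, c1ccc(cc1)P(c1ccccc1)c1ccccc1
Why: SN2 quaternisation of the primary α-bromoketone under neutral conditions (no benzofuranone closure), then deprotonation to the keto-stabilised ylide.

**Right half (benzoic acid half)**

Step 9
Reactants: 13 but-2-ynoic acid
Product: 14 benzyl but-2-ynoate
Conditions: BnBr, K2CO3, DMF, rt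
Reagents that add atoms: benzyl bromide, BrCc1ccccc1
Why: Carboxylate O-alkylation; the mild base avoids alkyne-to-allene isomerisation.

Step 10
Reactants: 14 benzyl but-2-ynoate; 3 Chan's diene
Product: 15 benzyl 2,4-dihydroxy-6-methylbenzoate (benzyl orsellinate)
Conditions: 3 (2 equiv), xylene or neat, 120–130 °C, sealed tube; then 1 M HCl/THF, rt
Reagents that add atoms: none
Why: Diels–Alder/aromatisation with the same regiochemistry as step 5, placing the ester between OH and CH3 and delivering the benzyl ester directly.

Step 11
Reactants: 15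
Product: 16 benzyl 2,4-bis(benzyloxy)-6-methylbenzoate
Conditions: BnBr (2.5 equiv), K2CO3, cat. TBAI, DMF, 60 °C
Reagents that add atoms: benzyl bromide, BrCc1ccccc1
Why: Exhaustive Williamson etherification; heating forces the chelated 2-OH to react.

Step 12
Reactants: 16
Product: 17 2-[3,5-bis(benzyloxy)-2-(benzyloxycarbonyl)phenyl]acetic acid
Conditions: LDA (1.2 equiv), THF, −78 °C, 30 min; CO2 (g), −78 °C → rt; aq. citric acid
Reagents that add atoms: carbon dioxide, O=C=O
Why: Lateral (benzylic) lithiation of the o-toluate followed by carboxylation; the di-ortho-substituted ester resists self-condensation at −78 °C.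

**Fragment coupling and completion**

Step 13
Reactants: 12 phosphorane; 17 acid
Product: 18 3-(benzyloxy)-5-heptyl-2-[2-(triphenyl-λ5-phosphanylidene)acetyl]phenyl 2-[3,5-bis(benzyloxy)-2-(benzyloxycarbonyl)phenyl]acetate
Conditions: EDC·HCl, DMAP (0.2 equiv), CH2Cl2, 0 °C → rt
Reagents that add atoms: none
Why: Steglich esterification; the phenol/phenoxide is acylated faster than the hindered, keto-stabilised ylide carbon.

Step 14
Reactants: 18
Product: 19 benzyl 2,4-bis(benzyloxy)-6-{[7-(benzyloxy)-5-heptyl-4-oxo-4H-chromen-2-yl]methyl}benzoate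
Conditions: toluene, 110 °C (−Ph3P=O)
Reagents that add atoms: none
Why: Intramolecular Wittig olefination of the aryl ester carbonyl closes the pyranone; the ylide is too weakly basic to enolise the arylacetate CH2, and there is no free ketone for the competing aldol closure to a 3-aryl-4-methylcoumarin.

Step 15
Reactants: 19
Product: 20 siphulin
Conditions: H2 (1 atm), 10% Pd/C, EtOAc/MeOH, rt, monitored closely; filter, concentrate below 30 °C
Reagents that add atoms: none
Why: Neutral hydrogenolysis removes three benzyl ethers and the benzyl ester at room temperature, avoiding the acid and heat that decarboxylate orsellinic-type acids; the chromone C2=C3 bond is reduced only slowly under these conditions.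

**Compound list**
1 | methyl acetoacetate | CC(=O)CC(=O)OC | starting material
2 | methyl 3-(trimethylsilyloxy)but-2-enoate (E/Z mixture) | COC(=O)C=C(C)O[Si](C)(C)C | intermediate
3 | 1-methoxy-1,3-bis(trimethylsilyloxy)buta-1,3-diene (E/Z not defined) | COC(O[Si](C)(C)C)=CC(=C)O[Si](C)(C)C | intermediate
4 | 1-bromoheptane | CCCCCCCBr | starting material
5 | lithium acetylide–ethylenediamine complex | [Li]C#C.NCCN | starting material
6 | non-1-yne | CCCCCCCC#C | intermediate
7 | N-methoxy-N-methylacetamide | CON(C)C(C)=O | starting material
8 | undec-3-yn-2-one | CCCCCCCC#CC(C)=O | intermediate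
9 | 1-(2-heptyl-4,6-dihydroxyphenyl)ethan-1-one | CCCCCCCc1cc(O)cc(O)c1C(C)=O | intermediate
10 | 1-[4-(benzyloxy)-2-heptyl-6-hydroxyphenyl]ethan-1-one | CCCCCCCc1cc(OCc2ccccc2)cc(O)c1C(C)=O | intermediate
11 | 1-[4-(benzyloxy)-2-heptyl-6-hydroxyphenyl]-2-bromoethan-1-one | CCCCCCCc1cc(OCc2ccccc2)cc(O)c1C(=O)CBr | intermediate
12 | 1-[4-(benzyloxy)-2-heptyl-6-hydroxyphenyl]-2-(triphenyl-λ5-phosphanylidene)ethan-1-one | CCCCCCCc1cc(OCc2ccccc2)cc(O)c1C(=O)C=P(c1ccccc1)(c1ccccc1)c1ccccc1 | intermediate
13 | but-2-ynoic acid | CC#CC(=O)O | starting material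
14 | benzyl but-2-ynoate | CC#CC(=O)OCc1ccccc1 | intermediate
15 | benzyl 2,4-dihydroxy-6-methylbenzoate | Cc1cc(O)cc(O)c1C(=O)OCc1ccccc1 | intermediate
16 | benzyl 2,4-bis(benzyloxy)-6-methylbenzoate | Cc1cc(OCc2ccccc2)cc(OCc2ccccc2)c1C(=O)OCc1ccccc1 | intermediate
17 | 2-[3,5-bis(benzyloxy)-2-(benzyloxycarbonyl)phenyl]acetic acid | OC(=O)Cc1cc(OCc2ccccc2)cc(OCc2ccccc2)c1C(=O)OCc1ccccc1 | intermediate
18 | aryl ester–phosphorane (name as in step 13) | CCCCCCCc1cc(OCc2ccccc2)cc(OC(=O)Cc2cc(OCc3ccccc3)cc(OCc3ccccc3)c2C(=O)OCc2ccccc2)c1C(=O)C=P(c1ccccc1)(c1ccccc1)c1ccccc1 | intermediate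
19 | benzyl 2,4-bis(benzyloxy)-6-{[7-(benzyloxy)-5-heptyl-4-oxo-4H-chromen-2-yl]methyl}benzoate | CCCCCCCc1cc(OCc2ccccc2)cc2oc(Cc3cc(OCc4ccccc4)cc(OCc4ccccc4)c3C(=O)OCc3ccccc3)cc(=O)c12 | intermediate
20 | siphulin | CCCCCCCc1cc(O)cc2oc(Cc3cc(O)cc(O)c3C(=O)O)cc(=O)c12 | target

**Totals**
Total step count: 15.
Longest linear sequence: 9 steps (4 → 6 → 8 → 9 → 10 → 11 → 12 → 18 → 19 → 20; the same length from 1 via diene 3).

**Three steps most likely to fail**
1. Step 10 (and, less so, step 5): the thermal Diels–Alder of the sensitive diene with a β-alkyl alkynoate may be sluggish and low-yielding. Fallback: build the orsellinate ring by Michael–Claisen annulation of methyl acetoacetate with methyl crotonate (NaOMe), then oxidative aromatisation (I2/DMSO), O-benzylation, and ester exchange (KOH/DMSO, then BnBr) to reach 16.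
2. Steps 13/14: C-acylation of the ylide, or acyl migration instead of olefination, would stop the chromone closure. Fallback: drop the ylide and form the C2–C3 bond by a crossed Claisen condensation of the methyl ester of 17 with the LiHMDS-generated dianion of ketone 10, then TsOH cyclodehydration of the β-diketone to 19.
3. Step 7: ring bromination of the electron-rich arene may compete with α-bromination. Fallback: install the halogen before the arene exists by acylating lithiated 6 with 2-chloro-N-methoxy-N-methylacetamide and running the Diels–Alder on 1-chloroundec-3-yn-2-one; quaternise with PPh3 before any base is used, and benzylate the 4-OH at the ylide stage.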